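The data come from a simulation from invented constants.

The target is made from the starting material by the free catalyst and then turns on into its isomer, while added ligand slows the whole flask, so I need to know how far each flask has travelled along that path by the time it is stopped.

| setting | gamma | theta | epsilon | larch | oak | ash |
|---|---|---|---|---|---|---|
| starting material | 0.80 M | 0.80 M | 0.80 M | 0.80 M | 0.80 M | 0.80 M |
| free catalyst | 3.1 mol% | 3.1 mol% | 3.1 mol% | 3.1 mol% | 3.1 mol% | 3.1 mol% |
| added ligand | 14 mM | 39 mM | 70 mM | 18 mM | 36 mM | 72 mM |
| remark | run made earlier | run made earlier | run made earlier |  |  |  |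
| time |  |  |  | 15 min | 15 min | 15 min |

| run | time / min | starting material / % | target / % | isomer of the product / % | catalyst intermediate / % |
|---|---|---|---|---|---|
| gamma | 0.667 | 84.2 | 15.2 | 0.4 | 0 |
| gamma | 1.33 | 72.3 | 26.0 | 2.6 | 0 |
| gamma | 3.00 | 47.1 | 40.5 | 9.8 | 0.7 |
| gamma | 8.00 | 13.5 | 47.2 | 39.7 | 0 |
| theta | 1.00 | 91.0 | 7.3 | 0.9 | 0 |
| theta | 2.50 | 81.2 | 17.0 | 1.4 | 0.2 |
| theta | 5.00 | 67.6 | 28.9 | 4.0 | 0 |
| theta | 8.00 | 53.6 | 38.8 | 7.3 | 0.3 |
| epsilon | 0.667 | 97.7 | 3.2 | 0 | 0 |
| epsilon | 1.33 | 94.6 | 5.3 | 0.3 | 0.3 |
| epsilon | 3.00 | 89.5 | 10.0 | 0.1 | 0 |
| epsilon | 8.00 | 76.0 | 22.2 | 1.6 | 0.9 |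

(readings scatter by 0.5 percentage points)

1. which of these there is most of at the end, counted by the starting material in it, larch (isomer of the product / target / catalyst intermediate / starting material)
2. which of these there is most of at the end, counted by the starting material in it, oak (isomer of the product / target / catalyst intermediate / starting material)
3. which of these there is most of at the end, counted by the starting material in it, ash (isomer of the product / target / catalyst intermediate / starting material)
4. amount of the one of these that there is most of at the end, in percent of the starting material charged, larch
5. amount of the one of these that there is most of at the end, in percent of the starting material charged, oak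
6. amount of the one of these that there is most of at the end, in percent of the starting material charged, ash



In each run the logarithm of the starting material falls nearly straight (pseudo-first-order), so the last reading gives each run a constant k: 0.250 min⁻¹ in gamma, 0.0780 min⁻¹ in theta, 0.0343 min⁻¹ in epsilon.

I take target going on to isomer with a constant 0.5 of k, nothing flowing back. If a is the fraction of starting material left, target is then 2(√a − a) and isomer the square of (1 − √a). For gamma's last reading this gives 46.5% of target against 47.2% read.

So under this assumption one number places a flask: x = k·t, the progress, with a = e^(−x). Target overtakes starting material at x = 0.811, and isomer overtakes target at x = 2.20.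

Interpolating 1/k linearly in added ligand, with a short extrapolation for ash, I get 2.77 for larch, 1.27 for oak and 0.497 for ash. Oak's figure is its progress, k times time. Larch lies beyond the second mark, oak between the marks, and ash before the first. I therefore expect isomer at 56.3% in larch, target at 49.8% in oak and starting material at 60.8% in ash.

The forecast says isomer of the product at 59% in larch, target at 50% in oak and starting material at 60.5% in ash, on a starting material that “falls first-order in every run”, with the same leaders as mine and larch higher than my figure.

The flasks give isomer of the product at 55.5% in larch, target at 49.0% in oak and starting material at 61.3% in ash.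

    starting material + free catalyst → catalyst intermediate (k = 0.302 M⁻¹ s⁻¹)
    catalyst intermediate → free catalyst + target (k = 5.77 s⁻¹)
    free catalyst + added ligand ⇌ idle complex (K = 264 M⁻¹, k = 13.3 M⁻¹ s⁻¹)
    target + free catalyst ⇌ isomer of the product + free catalyst, rate k4*[free catalyst]*[target] forward; the back reaction follows from the equilibrium constant (K = 2.78, k = 0.178 M⁻¹ s⁻¹)

In oak, starting material takes free catalyst at 0.50 of the rate at which added ligand takes it at the start and 0.31 at 15.0 min, forward steps alone. Free catalyst in oak stands at 19.0% of the catalyst charged at 7.50 min and 19.1% at 15.0 min, with idle complex at 80.7%, and oak's progress 1.27 gave 28.1% of starting material where the flask holds 27.4%. Oak stopped at 10 min has progress 0.850, past 0.811, so I expect target leading at 45.3%. That flask holds 44.6% of target against 42.0% of starting material.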